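**Assumption:** chromene numbering is used for the target (O1, C2, C3, C4, C4a, C5 to C8, C8a); ring A is its benzo ring and ring B the 4-hydroxyphenyl ring. The target has no stereocentre, and its C3=C4 bond is cis because it lies in the pyran ring. Compounds 1, 2, 5 and 7 are taken to be commercial.

## The problem

Target 10 is a linear pyrano-dihydrochalcone: a 2,2-dimethyl-2H-chromene whose ring A carries a 3-(4-hydroxyphenyl)propanoyl group at C6, a hydroxyl at C7 and a prenyl group at C8, so that only C5 bears hydrogen. With no stereocentre, the difficulty is purely regiochemical. Three different carbon substituents must be placed on the three nucleophilic carbons of one resorcinol nucleus. Of the two resorcinol oxygens, the one para to the ketone (O1 on C8a) must enter the pyran, while the one ortho to the ketone (on C7) stays free and chelated; the fusion is therefore linear. The prenyl group must go to the carbon between the two oxygens, the most hindered site and the one where O-alkylation competes. The sensitive groups are the prenyl alkene (flanked by two phenolic oxygens and prone to acid-induced closure to a chroman), the chromene C3=C4 bond (intolerant of strong acid, oxidants and hydrogenation) and three free phenols. This excludes hydrogenolysis and strong Lewis acids late in the route and favours a route without protecting groups. The enabling feature is that C4a carries a two-carbon alkene (C4=C3) ending at the oxygen-bearing quaternary C2: C4, C3, C2 and the two methyls are the skeleton of 2-methylbut-3-en-2-ol (7) bonded to the arene through its terminal carbon. A halogen at C4a is therefore enough to bring in every pyran carbon by a Heck reaction, and in 4-bromoresorcinol (1) that halogen is already present and first blocks the one position where acylation and prenylation could go astray.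

## Retrosynthesis

**O1–C2 bond of 10.** Cutting this bond opens the pyran to the E tertiary allylic alcohol 8. It is preferred to cutting O1–C2 and C4a–C4 together, which would need a C–H at C4a and would give up the halogen as a control element in the earlier steps. Precursor 8 has no ring beyond the two benzene rings. The forward reaction has to ionise the tertiary allylic alcohol under acid mild enough to spare the prenyl group; the vinyl ortho-quinone methide 9 that results has lost the E geometry and closes by oxa-6π electrocyclisation. Only one phenol is ortho to the side chain, so only the linear chromene can form.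

**C4a–C4 bond of 8.** Cutting this bond gives aryl bromide 6 and the commodity alcohol 7. Cutting C4=C3 instead (olefination of a C4a aldehyde) or C3–C2 (addition to an enone) would require a formyl group at C4a and a functionalised C4 or C3 reagent, at a cost of several steps. The Heck disconnection removes five carbons in one step and leaves an arene with a single halogen. The forward reaction must arylate the terminal carbon of 7, leave the prenyl alkene alone and tolerate three free phenols. This is the key step.

**C8–CH2 bond of 6 (prenyl group).** Cutting this bond gives bromoketone 4 and prenyl bromide (5). Prenylation is placed after acylation because the ketone makes the para phenol of 4 much the most acidic of the three hydroxyls, so it alone is ionised by one equivalent of base. The bromine occupies the other ortho carbon, so the carbon between the two oxygens is the only carbon site. Prenylating 1 directly would face two open activated carbons. The forward reaction must favour C- over O-alkylation.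

**C6–C(=O) bond of 4.** Cutting the aryl–carbonyl bond gives 1 and phloretic acid (2), both commercial. In 1 only one carbon is both activated (ortho and para to the hydroxyls) and unhindered, so a Friedel–Crafts acylation has a single site. A chalcone route by aldol condensation would need a later conjugate reduction in the presence of an aryl bromide, whereas 2 supplies the saturated chain and ring B ready-made. The forward reaction has to tolerate the free phenol of 2 and keep the bromine in place; the product is formed as its difluoroboron chelate 3 and released on work-up.

## Roads not taken

**Alternative 1:** Ring A is built from acyclic pieces by cutting C6–C7 and C4a–C5. A Diels–Alder reaction joins the bis(silyloxy) diene A2, which carries the prenyl group on its central carbon, with the terminal ynone A3, which carries ring B as a silyl ether. Elimination of the methoxy group from the cycloadduct aromatises it to A1.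
- Merits: the prenyl position is fixed by the carbon skeleton of A2, so no C- versus O-alkylation question arises. In this respect it is better than step 2 of the chosen plan. Polarity matching of diene and ynone also fixes the ketone position.
- Weak points: A1 has hydrogen at C4a, so the pyran must still be added by condensation with the enal A4. Ring B needs protection and deprotection. A2 is a moisture-sensitive ketene acetal that must be made and used fresh, and its central substituent slows cycloaddition. Terminal ynones tend to give open-chain Mukaiyama–Michael adducts. The route builds a benzene ring that can be bought.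
- Comparison: the chosen plan offers about half the step count, no protecting groups and a commercial aromatic core, and its bromine leaves only one carbon site for prenylation; it accepts a less clean prenylation in exchange.

**Alternative 2:** The cut lies inside the prenyl group, at its CH2–CH= bond. The Grignard reagent A7 converts the carbonate A6 into an ortho-quinone methide at the C8 methylene (carbonate transfer to the alkoxide, then elimination) and adds to it, giving the chromenol A5.
- Merits: bond formation at carbon is unambiguous and mild, and it is more selective than step 2 of the chosen plan.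
- Weak points: A5 lacks the C6 acyl chain. The ketone would have to be introduced last, on an acid-sensitive chromene with a prenyl group next to a free phenol, where the hot Lewis acid of step 1 could not be used; milder indirect acylations add steps. A6 needs several steps of its own, including a linear-versus-angular chromene question and protecting-group changes.
- Comparison: the chosen plan puts the harshest step first, on the robust compound 1, and reaches the target in four steps; in return it has the ambident phenoxide of step 2 to manage.

**Alternative 3:** The cut is the CH2–aryl bond of the propanoyl chain. A rhodium-catalysed conjugate addition transfers the aryl group of boronic acid A10 to the terminal carbon of the ring A vinyl ketone A9, giving the bis-silyl ether A8; desilylation then gives 10.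
- Merits: the key step is neutral and mild, tolerates chromene and prenyl, and is convergent. It allows late variation of ring B, which makes it the better route for analogues, and the final fluoride deprotection is gentle.
- Weak points: the bond formed is one that 2 supplies ready-made. All the regiochemical work on ring A (prenyl, linear pyran, acyl) must be done beforehand to reach A9. A methyl ketone must be converted into a polymerisable vinyl ketone, and the hindered chelated C7 hydroxyl must be silylated to prevent intramolecular oxa-Michael closure. Two silyl ethers are added and removed.
- Comparison: the chosen plan offers brevity and a key step that forms a bond nothing commercial provides; it gives up the modularity in ring B.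

Key step: step 3

## Route

**Step 1**
Reactants: 1 4-bromoresorcinol (4-bromobenzene-1,3-diol); 2 3-(4-hydroxyphenyl)propanoic acid (phloretic acid)
Product: 4 1-(5-bromo-2,4-dihydroxyphenyl)-3-(4-hydroxyphenyl)propan-1-one, via difluoroboron chelate 3 (not isolated)
Conditions: BF3·OEt2 (neat), 90 °C; then MeOH–H2O, 60 °C
Reagents that add atoms: none
Why: Friedel–Crafts (Nencki-type) acylation of a resorcinol by a free carboxylic acid in BF3·OEt2, a standard entry to resorcinol aryl ketones from arylacetic and arylpropanoic acids; in 1 only the carbon ortho to one hydroxyl and para to the other is activated and unhindered, the other such carbon bearing bromine. The ketone is held as chelate 3 (BF2 bridging the ortho phenolic oxygen and the carbonyl oxygen), which deactivates the ring to a second acylation and is hydrolysed to 4 in warm aqueous methanol.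

**Step 2**
Reactants: 4 1-(5-bromo-2,4-dihydroxyphenyl)-3-(4-hydroxyphenyl)propan-1-one; 5 1-bromo-3-methylbut-2-ene (prenyl bromide)
Product: 6 1-[5-bromo-2,4-dihydroxy-3-(3-methylbut-2-enyl)phenyl]-3-(4-hydroxyphenyl)propan-1-one
Conditions: KOH (1.1 equiv), H2O, 0 °C to rt
Reagents that add atoms: none
Why: C-alkylation of a phenoxide in water, the usual direct route to 3-prenyl-2,4-dihydroxyaryl ketones; one equivalent of base ionises only the phenol para to the ketone, and water solvates the oxyanion and directs the allylic bromide to the ortho carbon. The other ortho carbon carries bromine, so the carbon between the two oxygens is the only carbon site, and the ring B phenol stays protonated.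

**Step 3**
Reactants: 6 1-[5-bromo-2,4-dihydroxy-3-(3-methylbut-2-enyl)phenyl]-3-(4-hydroxyphenyl)propan-1-one; 7 2-methylbut-3-en-2-ol
Product: 8 1-[2,4-dihydroxy-5-[(E)-3-hydroxy-3-methylbut-1-enyl]-3-(3-methylbut-2-enyl)phenyl]-3-(4-hydroxyphenyl)propan-1-one
Conditions: 7 (3 equiv), Pd(OAc)2 (5 mol %), P(o-tolyl)3 (15 mol %), Et3N, MeCN, 100 °C, sealed tube
Reagents that add atoms: none
Why: Pd(OAc)2 is reduced in the flask by the phosphine and the amine to zerovalent palladium, which adds oxidatively to the only C–Br bond of 6, at the future C4a. The monosubstituted alkene of 7 then undergoes syn migratory insertion with the aryl group going to its terminal carbon, which forms the C4a–C4 bond and leaves palladium on the carbon next to the carbinol. The carbinol carbon has no hydrogen, so syn β-hydride elimination can only take the benzylic hydrogen; the styrenyl E alkene of 8 is the single outcome, no carbonyl compound can arise, and Et3N takes up HBr to return zerovalent palladium. This is a Mizoroki–Heck arylation, and the closest known case is the coupling of aryl bromides and ortho-halophenols with 2-methylbut-3-en-2-ol under Pd(OAc)2, P(o-tolyl)3 and Et3N. No ring closes and no stereocentre forms; the E geometry follows from syn insertion and syn elimination through the less crowded rotamer. The step needs terminal regioselectivity and chemoselectivity over the prenyl alkene, and the substrate secures both: the quaternary carbinol shields the internal carbon of 7, and the trisubstituted prenyl alkene is too hindered to insert and lies meta to palladium, out of intramolecular reach. The phenols are carried free, and any 8 that already closes to 10 in the hot mixture is on the way to the target.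

**Step 4**
Reactants: 8 1-[2,4-dihydroxy-5-[(E)-3-hydroxy-3-methylbut-1-enyl]-3-(3-methylbut-2-enyl)phenyl]-3-(4-hydroxyphenyl)propan-1-one
Product: 10 1-[7-hydroxy-2,2-dimethyl-8-(3-methylbut-2-enyl)-2H-chromen-6-yl]-3-(4-hydroxyphenyl)propan-1-one, via vinyl ortho-quinone methide 9 (not isolated)
Conditions: PPTS (10 mol %), toluene, 80 °C
Reagents that add atoms: none
Why: Acid-catalysed cyclodehydration of an ortho-(3-hydroxy-3-methylbut-1-enyl)phenol to a 2,2-dimethyl-2H-chromene; the weak acid ionises the tertiary allylic alcohol, loss of the phenolic proton gives 9, in which the former E alkene is a freely rotating single bond, and oxa-6π electrocyclisation forms the O1–C2 bond. Only one phenol is ortho to the side chain, so the fusion is linear, and PPTS is expected to be too weak to add a phenol across the prenyl alkene.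

## Compound list

1 | 4-bromoresorcinol (4-bromobenzene-1,3-diol) | Oc1ccc(Br)c(O)c1 | starting material
2 | 3-(4-hydroxyphenyl)propanoic acid (phloretic acid) | OC(=O)CCc1ccc(O)cc1 | starting material
3 | difluoroboron chelate of 4: 6-bromo-2,2-difluoro-7-hydroxy-4-[2-(4-hydroxyphenyl)ethyl]-1,3,2-benzodioxaborinine, zwitterionic form, BF2 bridging the ortho phenolic oxygen and the ketone oxygen | Oc1cc2c(cc1Br)C(CCc1ccc(O)cc1)=[O+][B-](F)(F)O2 | intermediate
4 | 1-(5-bromo-2,4-dihydroxyphenyl)-3-(4-hydroxyphenyl)propan-1-one | O=C(CCc1ccc(O)cc1)c1cc(Br)c(O)cc1O | intermediate
5 | 1-bromo-3-methylbut-2-ene (prenyl bromide) | CC(C)=CCBr | starting material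
6 | 1-[5-bromo-2,4-dihydroxy-3-(3-methylbut-2-enyl)phenyl]-3-(4-hydroxyphenyl)propan-1-one | CC(C)=CCc1c(O)c(C(=O)CCc2ccc(O)cc2)cc(Br)c1O | intermediate
7 | 2-methylbut-3-en-2-ol | C=CC(C)(C)O | starting material
8 | 1-[2,4-dihydroxy-5-[(E)-3-hydroxy-3-methylbut-1-enyl]-3-(3-methylbut-2-enyl)phenyl]-3-(4-hydroxyphenyl)propan-1-one | CC(C)=CCc1c(O)c(C(=O)CCc2ccc(O)cc2)cc(/C=C/C(C)(C)O)c1O | intermediate
9 | 3-hydroxy-4-[3-(4-hydroxyphenyl)propanoyl]-2-(3-methylbut-2-enyl)-6-(3-methylbut-2-enylidene)cyclohexa-2,4-dien-1-one (vinyl ortho-quinone methide, exocyclic geometry not fixed) | CC(C)=CCC1=C(O)C(C(=O)CCc2ccc(O)cc2)=CC(=CC=C(C)C)C1=O | intermediate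
10 | 1-[7-hydroxy-2,2-dimethyl-8-(3-methylbut-2-enyl)-2H-chromen-6-yl]-3-(4-hydroxyphenyl)propan-1-one | CC(C)=CCc1c(O)c(C(=O)CCc2ccc(O)cc2)cc2c1OC(C)(C)C=C2 | target

## Step count and risks

Total step count: 4. Longest linear sequence: 4 steps (1 → 4 → 6 → 8 → 10).

**Step 3 (key step).** The likely failure is slow oxidative addition. The bromide is ortho and para to two oxygen donors and the neighbouring phenol is partly ionised by Et3N, so the catalyst may decompose to palladium metal before turnover and hydrodebromination may take over. At 100 °C the tertiary alcohol may also dehydrate toward a diene. The fallback forms the same bond by Suzuki–Miyaura coupling, which runs at lower temperature with a dialkylbiarylphosphine suited to electron-rich bromophenols and transfers a preformed E alkene. It sets out from 6. The partner is (E)-2-methyl-4-(4,4,5,5-tetramethyl-1,3,2-dioxaborolan-2-yl)but-3-en-2-ol F1, made from 2-methylbut-3-yn-2-ol by copper-catalysed borylation with bis(pinacolato)diboron (CuCl, NaOt-Bu, Xantphos, MeOH). Coupling of 6 with F1 under Pd(OAc)2, SPhos, K3PO4, dioxane–H2O, 70 °C should give 8, where the route is rejoined.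

**Step 2.** The likely failure is O-alkylation of the ambident phenoxide, with a second alkylation of the product or of the ring B phenol if base is in excess, so that 6 would be one component of a mixture. The fallback delivers the prenyl group intramolecularly by a Claisen rearrangement and sets out from 4. Copper-catalysed etherification of the most acidic phenol with 3-chloro-3-methylbut-1-yne (CuCl2 cat., DBU, MeCN, 0 °C) should give 1-[5-bromo-2-hydroxy-4-(2-methylbut-3-yn-2-yloxy)phenyl]-3-(4-hydroxyphenyl)propan-1-one F2. Semihydrogenation (H2, Pd/CaCO3 poisoned with Pb(OAc)2, quinoline, EtOAc) should give 1-[5-bromo-2-hydroxy-4-(2-methylbut-3-en-2-yloxy)phenyl]-3-(4-hydroxyphenyl)propan-1-one F3. Heating F3 in N,N-diethylaniline at 130 °C should bring about the [3,3] shift to the only ortho carbon that bears hydrogen, the other being blocked by bromine, and give 6, where the route is rejoined.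

**Step 1.** The likely failure is loss or migration of bromine in hot BF3·OEt2 (protodebromination, or transfer of bromine to the ring B phenol), together with self-acylation of 2 on its own phenol ring. The fallback is a Hoesch reaction, which runs at 0 °C, and sets out from 1. Condensation with commercially available 3-(4-hydroxyphenyl)propanenitrile F4 (ZnCl2, HCl gas, Et2O, 0 °C) should give the ketiminium salt 4-bromo-6-[3-(4-hydroxyphenyl)propanimidoyl]benzene-1,3-diol hydrochloride F5. Hydrolysis in hot water should give 4, where the route is rejoined.

**Step 4.** The likely failure is acid-induced addition of a flanking phenol across the prenyl alkene (chroman formation), or elimination and oligomerisation of the allyl cation instead of ring closure. The fallback builds the pyran under basic conditions by a different bond set and sets out from 6. Reductive removal of bromine (Pd(OAc)2, PPh3, HCO2H, Et3N, DMF, 80 °C) should give 1-[2,4-dihydroxy-3-(3-methylbut-2-enyl)phenyl]-3-(4-hydroxyphenyl)propan-1-one F6. Condensation of F6 with 3-methylbut-2-enal in pyridine at 120 °C should pass through the same quinone methide 9 and its electrocyclisation. The only free carbon ortho to a phenol is the future C4a, so this should give 10, where the route is rejoined at the target.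

## Further compounds

F1 | step 3 | (E)-2-methyl-4-(4,4,5,5-tetramethyl-1,3,2-dioxaborolan-2-yl)but-3-en-2-ol | CC(C)(O)/C=C/B1OC(C)(C)C(C)(C)O1
F2 | step 2 | 1-[5-bromo-2-hydroxy-4-(2-methylbut-3-yn-2-yloxy)phenyl]-3-(4-hydroxyphenyl)propan-1-one | C#CC(C)(C)Oc1cc(O)c(C(=O)CCc2ccc(O)cc2)cc1Br
F3 | step 2 | 1-[5-bromo-2-hydroxy-4-(2-methylbut-3-en-2-yloxy)phenyl]-3-(4-hydroxyphenyl)propan-1-one | C=CC(C)(C)Oc1cc(O)c(C(=O)CCc2ccc(O)cc2)cc1Br
F4 | step 1 | 3-(4-hydroxyphenyl)propanenitrile | N#CCCc1ccc(O)cc1
F5 | step 1 | 4-bromo-6-[3-(4-hydroxyphenyl)propanimidoyl]benzene-1,3-diol hydrochloride | [NH2+]=C(CCc1ccc(O)cc1)c1cc(Br)c(O)cc1O.[Cl-]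
F6 | step 4 | 1-[2,4-dihydroxy-3-(3-methylbut-2-enyl)phenyl]-3-(4-hydroxyphenyl)propan-1-one | CC(C)=CCc1c(O)ccc(C(=O)CCc2ccc(O)cc2)c1O
A1 | alternative 1 | 1-[2,4-dihydroxy-3-(3-methylbut-2-enyl)phenyl]-3-[4-(tert-butyldimethylsilyloxy)phenyl]propan-1-one | CC(C)=CCc1c(O)ccc(C(=O)CCc2ccc(O[Si](C)(C)C(C)(C)C)cc2)c1O
A2 | alternative 1 | 1-methoxy-2-(3-methylbut-2-enyl)-1,3-bis(trimethylsilyloxy)buta-1,3-diene | C=C(O[Si](C)(C)C)C(CC=C(C)C)=C(OC)O[Si](C)(C)C
A3 | alternative 1 | 5-[4-(tert-butyldimethylsilyloxy)phenyl]pent-1-yn-3-one | C#CC(=O)CCc1ccc(O[Si](C)(C)C(C)(C)C)cc1
A4 | alternative 1 | 3-methylbut-2-enal | CC(C)=CC=O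
A5 | alternative 2 | 2,2-dimethyl-8-(3-methylbut-2-enyl)-2H-chromen-7-ol | CC(C)=CCc1c(O)ccc2C=CC(C)(C)Oc12
A6 | alternative 2 | tert-butyl [8-(hydroxymethyl)-2,2-dimethyl-2H-chromen-7-yl] carbonate | CC1(C)C=Cc2ccc(OC(=O)OC(C)(C)C)c(CO)c2O1
A7 | alternative 2 | 2-methylprop-1-enylmagnesium bromide | CC(C)=C[Mg]Br
A8 | alternative 3 | 1-[7-(tert-butyldimethylsilyloxy)-2,2-dimethyl-8-(3-methylbut-2-enyl)-2H-chromen-6-yl]-3-[4-(tert-butyldimethylsilyloxy)phenyl]propan-1-one | CC(C)=CCc1c(O[Si](C)(C)C(C)(C)C)c(C(=O)CCc2ccc(O[Si](C)(C)C(C)(C)C)cc2)cc2c1OC(C)(C)C=C2
A9 | alternative 3 | 1-[7-(tert-butyldimethylsilyloxy)-2,2-dimethyl-8-(3-methylbut-2-enyl)-2H-chromen-6-yl]prop-2-en-1-one | CC(C)=CCc1c(O[Si](C)(C)C(C)(C)C)c(C(=O)C=C)cc2c1OC(C)(C)C=C2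
A10 | alternative 3 | 4-(tert-butyldimethylsilyloxy)phenylboronic acid | CC(C)(C)[Si](C)(C)Oc1ccc(B(O)O)cc1
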